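**Retrosynthetic overview**

- The p-coumarate is attached last, by acylating the single free primary alcohol (C9–OH) of a silyl-protected dihydrobenzofuran core, followed by global desilylation.
- The strategy rests on the O1–C2 bond of the 2,3-dihydrobenzofuran (O1, C2, C3, C3a, C7a). It is benzylic, and the guaiacyl ring on C2 carries an oxygen para to C2, so C2 can be ionised and re-closed. The ring is therefore opened at O1–C2 to a 2-(2-hydroxyaryl)-1-arylpropane-1,3-diol, and the C2 configuration is set only at ring closure, by C3.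
- C3, the only centre needing reagent control, and the C2–C3 bond come from an Evans syn-aldol of an arylacetyl imide ((R)-4-benzyloxazolidinone) with O-silyl vanillin. Reductive removal of the auxiliary turns the imide carbonyl into the C9 hydroxymethyl arm.
- The arylacetic acid comes from dihydroconiferyl alcohol: O-allylation, silylation, Claisen rearrangement (sets the C3a–C bond ortho to the phenol), benzylation and oxidative cleavage of the allyl group.
- Both benzene rings are bought. The only ring formed is the dihydrofuran, in step 12.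

Key step: step 12

Remark: TIPS = triisopropylsilyl, TIPSO = triisopropylsilyloxy; dihydroconiferyl alcohol (1) is taken as a catalogue compound (it is otherwise one hydroboration–oxidation from eugenol), and the carbinol configuration written for 20–22 is the syn-aldol outcome, which step 12 erases.

**Step 1**
Reactants: 1 dihydroconiferyl alcohol [4-(3-hydroxypropyl)-2-methoxyphenol]; 2 allyl bromide
Product: 3 3-[4-(allyloxy)-3-methoxyphenyl]propan-1-ol
Conditions: K2CO3, acetone, reflux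
Reagents that add atoms: allyl bromide (2), C=CCBr
Why: Williamson ether synthesis; carbonate deprotonates the phenol but not the aliphatic alcohol, so O-allylation should be chemoselective.

**Step 2**
Reactants: 3 3-[4-(allyloxy)-3-methoxyphenyl]propan-1-ol; 4 triisopropylsilyl chloride
Product: 5 {3-[4-(allyloxy)-3-methoxyphenyl]propoxy}triisopropylsilane
Conditions: imidazole, DMF, rt
Reagents that add atoms: triisopropylsilyl chloride (4), CC(C)[Si](Cl)(C(C)C)C(C)C
Why: Imidazole-promoted silylation of a primary alcohol; TIPS is chosen because it should survive 190 °C, the oxidants, the boron triflate, hydride and the catalytic acid of step 12.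

**Step 3**
Reactants: 5 {3-[4-(allyloxy)-3-methoxyphenyl]propoxy}triisopropylsilane
Product: 7 2-allyl-6-methoxy-4-[3-(TIPSO)propyl]phenol, via Claisen dienone 6 (not isolated)
Conditions: N,N-diethylaniline, 190 °C
Reagents that add atoms: none
Why: Aromatic Claisen rearrangement; the [3,3] shift can only reach the unsubstituted ortho carbon (the other ortho position carries OMe, the para position the side chain), and dienone 6 tautomerises to the phenol.

**Step 4**
Reactants: 7 2-allyl-6-methoxy-4-[3-(TIPSO)propyl]phenol; 8 benzyl bromide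
Product: 9 1-allyl-2-(benzyloxy)-3-methoxy-5-[3-(TIPSO)propyl]benzene
Conditions: K2CO3, DMF, 50 °C
Reagents that add atoms: benzyl bromide (8), BrCc1ccccc1
Why: Williamson benzylation of the phenol; benzyl is orthogonal to TIPS and is later removed by neutral hydrogenolysis, before any acid is applied.

**Step 5**
Reactants: 9 1-allyl-2-(benzyloxy)-3-methoxy-5-[3-(TIPSO)propyl]benzene
Product: 11 2-{2-(benzyloxy)-3-methoxy-5-[3-(TIPSO)propyl]phenyl}acetaldehyde, via vicinal diol 10 (not isolated)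
Conditions: OsO4 (2 mol%), NaIO4, 2,6-lutidine, dioxane–H2O, rt
Reagents that add atoms: osmium tetroxide, O=[Os](=O)(=O)=O (catalytic, regenerated by sodium periodate, [Na+].[O-]I(=O)(=O)=O)
Why: Lemieux–Johnson oxidation; the terminal alkene is dihydroxylated and the diol cleaved in the same flask by periodate, with 2,6-lutidine suppressing over-oxidation, while the arene, benzyl ether and silyl ether are inert; the aldehyde is used crude.

**Step 6**
Reactants: 11 2-{2-(benzyloxy)-3-methoxy-5-[3-(TIPSO)propyl]phenyl}acetaldehyde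
Product: 12 2-{2-(benzyloxy)-3-methoxy-5-[3-(TIPSO)propyl]phenyl}acetic acid
Conditions: NaClO2, NaH2PO4, 2-methyl-2-butene, t-BuOH–H2O, 0 °C → rt
Reagents that add atoms: sodium chlorite, [Na+].[O-]Cl=O
Why: Pinnick oxidation; buffered chlorite oxidises only the aldehyde, and the alkene scavenger removes hypochlorous acid before it can chlorinate the electron-rich ring.

**Step 7**
Reactants: 12 2-{2-(benzyloxy)-3-methoxy-5-[3-(TIPSO)propyl]phenyl}acetic acid; 13 (R)-4-benzyloxazolidin-2-one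
Product: 15 (R)-4-benzyl-3-(2-{2-(benzyloxy)-3-methoxy-5-[3-(TIPSO)propyl]phenyl}acetyl)oxazolidin-2-one, via mixed pivalic anhydride 14 (not isolated)
Conditions: PivCl, Et3N, THF, −20 °C; then 13, LiCl, rt
Reagents that add atoms: (R)-4-benzyloxazolidin-2-one (13), O=C1N[C@H](Cc2ccccc2)CO1
Why: N-acylation of an Evans auxiliary through a mixed anhydride; the lithium-activated oxazolidinone attacks the less hindered arylacetyl carbonyl of 14 and not the pivaloyl one.

**Step 8**
Reactants: 16 vanillin; 4 triisopropylsilyl chloride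
Product: 17 3-methoxy-4-(TIPSO)benzaldehyde
Conditions: imidazole, DMF, rt
Reagents that add atoms: triisopropylsilyl chloride (4), CC(C)[Si](Cl)(C(C)C)C(C)C
Why: Phenol silylation; the aryl TIPS ether keeps the para oxygen as a donor for step 12 and should resist the hydride and acid steps better than smaller silyl groups.

**Step 9**
Reactants: 15 (R)-4-benzyl-3-(2-{2-(benzyloxy)-3-methoxy-5-[3-(TIPSO)propyl]phenyl}acetyl)oxazolidin-2-one; 17 3-methoxy-4-(TIPSO)benzaldehyde
Product: 20 (R)-4-benzyl-3-[(2R,3R)-2-{2-(benzyloxy)-3-methoxy-5-[3-(TIPSO)propyl]phenyl}-3-hydroxy-3-[3-methoxy-4-(TIPSO)phenyl]propanoyl]oxazolidin-2-one, via boron Z-enolate 18 (not isolated), via boron aldolate 19 (not isolated)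
Conditions: Bu2BOTf, i-Pr2NEt, CH2Cl2, −78 → 0 °C; 17, −78 → 0 °C; then pH 7 buffer, MeOH, H2O2, 0 °C
Reagents that add atoms: 3-methoxy-4-(TIPSO)benzaldehyde (17), COc1cc(C=O)ccc1O[Si](C(C)C)(C(C)C)C(C)C
Why: Evans boron syn-aldol; the Z-enolate 18 reacts through a Zimmerman–Traxler chair with the auxiliary carbonyl turned away, so the aldehyde adds to the enolate face opposite the benzyl group and the (R)-auxiliary should give the (2R,3R) adduct, whose α-carbon becomes (S)-C3 of the target once the carbonyl is reduced (the descriptor changes by priority only).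

**Step 10**
Reactants: 20 the (2R,3R)-syn-aldol imide
Product: 21 (1R,2S)-2-{2-(benzyloxy)-3-methoxy-5-[3-(TIPSO)propyl]phenyl}-1-[3-methoxy-4-(TIPSO)phenyl]propane-1,3-diol
Conditions: LiBH4, H2O (1 equiv), THF, 0 °C
Reagents that add atoms: none
Why: Reductive cleavage of the N-acyl oxazolidinone; borohydride attacks the exocyclic imide carbonyl and delivers the primary alcohol (C9) while releasing the auxiliary, and the low temperature is meant to keep retro-aldol and α-epimerisation from competing.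

**Step 11**
Reactants: 21 the (1R,2S)-diol benzyl ether
Product: 22 (1R,2S)-2-{2-hydroxy-3-methoxy-5-[3-(TIPSO)propyl]phenyl}-1-[3-methoxy-4-(TIPSO)phenyl]propane-1,3-diol
Conditions: H2 (1 atm), 10% Pd/C, EtOAc, rt
Reagents that add atoms: none
Why: Hydrogenolysis of an aryl benzyl ether; in neutral ethyl acetate the O-benzyl bond is cleaved far faster than the benzylic carbinol C–O bond, and silyl ethers are untouched.

**Step 12**
Reactants: 22 the (1R,2S)-phenol diol
Product: 24 {(2R,3S)-7-methoxy-2-[3-methoxy-4-(TIPSO)phenyl]-5-[3-(TIPSO)propyl]-2,3-dihydrobenzofuran-3-yl}methanol, via benzylic cation 23 (not isolated)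
Conditions: p-TsOH·H2O (10 mol%), CH2Cl2 (0.01 M), 0 °C → rt; Et3N quench
Reagents that add atoms: none
Why: Protonation of the benzylic C1–OH of 22 and loss of water give the planar cation 23, stabilised in its quinone-methide-like oxocarbenium form by the para O-TIPS group, so the carbinol configuration left by the aldol is erased. The ortho phenol on the C3 aryl group then attacks the cationic carbon in a 5-exo-trig closure, forming O1–C2 and the only new ring. The new C2 centre is controlled by the existing (S)-C3 centre: the guaiacyl group goes anti to the CH2OH arm in the envelope transition state, and because the benzylic aryl ether can re-ionise under the acid, any cis isomer should drain to the more stable trans-(2R,3S) product. The closest known reaction type is the acid-mediated dehydrative cyclisation of 2-(2-hydroxyaryl)-1-arylpropane-1,3-diols, the laboratory counterpart of biosynthetic quinone-methide capture in phenylcoumaran formation. The step needs chemoselective ionisation (only the benzylic carbinol ionises, and the primary alcohol could close only an oxetane) and retention of C3, which carries no carbonyl and is at risk only if the cation loses H-3; fast intramolecular capture, catalytic acid, low temperature and high dilution are meant to suppress that path, and TIPS ethers should tolerate anhydrous catalytic sulfonic acid.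

**Step 13**
Reactants: 25 p-coumaric acid; 4 triisopropylsilyl chloride
Product: 27 (E)-3-[4-(TIPSO)phenyl]prop-2-enoic acid, via bis-TIPS silyl ester 26 (not isolated)
Conditions: TIPSCl (2.3 equiv), imidazole, DMF, rt; then K2CO3, MeOH–THF–H2O, 0 °C; 1 M HCl to pH 3
Reagents that add atoms: triisopropylsilyl chloride (4), CC(C)[Si](Cl)(C(C)C)C(C)C
Why: Bis-silylation followed by selective solvolysis; the silyl ester is far more labile to carbonate than the aryl TIPS ether, so only the acid is set free.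

**Step 14**
Reactants: 24 the trans-(2R,3S)-dihydrobenzofuran alcohol; 27 (E)-3-[4-(TIPSO)phenyl]prop-2-enoic acid
Product: 28 {(2R,3S)-7-methoxy-2-[3-methoxy-4-(TIPSO)phenyl]-5-[3-(TIPSO)propyl]-2,3-dihydrobenzofuran-3-yl}methyl (E)-3-[4-(TIPSO)phenyl]prop-2-enoate
Conditions: EDC·HCl, DMAP, CH2Cl2, 0 °C → rt
Reagents that add atoms: (E)-3-[4-(TIPSO)phenyl]prop-2-enoic acid (27), O=C(O)/C=C/c1ccc(O[Si](C(C)C)(C(C)C)C(C)C)cc1
Why: Steglich esterification; the C9 primary alcohol is the only free hydroxyl in 24, so acylation is unambiguous and no stereocentre is touched.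

**Step 15**
Reactants: 28 the tris-TIPS ester
Product: 29 [(2R,3S)-2-(4-hydroxy-3-methoxyphenyl)-5-(3-hydroxypropyl)-7-methoxy-2,3-dihydrobenzofuran-3-yl]methyl (E)-3-(4-hydroxyphenyl)prop-2-enoate (CNP0202924.1)
Conditions: TBAF, AcOH (1:1, 4.5 equiv each), THF, 0 °C → rt
Reagents that add atoms: none
Why: Fluoride desilylation of two aryl and one primary alkyl silyl ether; acetic acid buffering keeps the phenoxides protonated, which should protect the cinnamate ester from acyl transfer and the C2–O1 bond from phenoxide-driven ring opening.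

**Compound list**

1 | dihydroconiferyl alcohol, 4-(3-hydroxypropyl)-2-methoxyphenol | COc1cc(CCCO)ccc1O | starting material
2 | allyl bromide | C=CCBr | starting material
3 | 3-[4-(allyloxy)-3-methoxyphenyl]propan-1-ol | COc1cc(CCCO)ccc1OCC=C | intermediate
4 | triisopropylsilyl chloride | CC(C)[Si](Cl)(C(C)C)C(C)C | starting material
5 | {3-[4-(allyloxy)-3-methoxyphenyl]propoxy}triisopropylsilane | COc1cc(CCCO[Si](C(C)C)(C(C)C)C(C)C)ccc1OCC=C | intermediate
6 | 6-allyl-2-methoxy-4-[3-(TIPSO)propyl]cyclohexa-2,4-dien-1-one (Claisen dienone) | COC1=CC(CCCO[Si](C(C)C)(C(C)C)C(C)C)=CC(CC=C)C1=O | intermediate (not isolated)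
7 | 2-allyl-6-methoxy-4-[3-(TIPSO)propyl]phenol | COc1cc(CCCO[Si](C(C)C)(C(C)C)C(C)C)cc(CC=C)c1O | intermediate
8 | benzyl bromide | BrCc1ccccc1 | starting material
9 | 1-allyl-2-(benzyloxy)-3-methoxy-5-[3-(TIPSO)propyl]benzene | COc1cc(CCCO[Si](C(C)C)(C(C)C)C(C)C)cc(CC=C)c1OCc1ccccc1 | intermediate
10 | 3-{2-(benzyloxy)-3-methoxy-5-[3-(TIPSO)propyl]phenyl}propane-1,2-diol | COc1cc(CCCO[Si](C(C)C)(C(C)C)C(C)C)cc(CC(O)CO)c1OCc1ccccc1 | intermediate (not isolated)
11 | 2-{2-(benzyloxy)-3-methoxy-5-[3-(TIPSO)propyl]phenyl}acetaldehyde | COc1cc(CCCO[Si](C(C)C)(C(C)C)C(C)C)cc(CC=O)c1OCc1ccccc1 | intermediate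
12 | 2-{2-(benzyloxy)-3-methoxy-5-[3-(TIPSO)propyl]phenyl}acetic acid | COc1cc(CCCO[Si](C(C)C)(C(C)C)C(C)C)cc(CC(=O)O)c1OCc1ccccc1 | intermediate
13 | (R)-4-benzyloxazolidin-2-one | O=C1N[C@H](Cc2ccccc2)CO1 | starting material
14 | mixed pivalic anhydride of 12 | COc1cc(CCCO[Si](C(C)C)(C(C)C)C(C)C)cc(CC(=O)OC(=O)C(C)(C)C)c1OCc1ccccc1 | intermediate (not isolated)
15 | (R)-4-benzyl-3-(2-{2-(benzyloxy)-3-methoxy-5-[3-(TIPSO)propyl]phenyl}acetyl)oxazolidin-2-one | COc1cc(CCCO[Si](C(C)C)(C(C)C)C(C)C)cc(CC(=O)N2[C@H](Cc3ccccc3)COC2=O)c1OCc1ccccc1 | intermediate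
16 | vanillin | COc1cc(C=O)ccc1O | starting material
17 | 3-methoxy-4-(TIPSO)benzaldehyde | COc1cc(C=O)ccc1O[Si](C(C)C)(C(C)C)C(C)C | intermediate
18 | (Z)-dibutylboron enolate of 15 | COc1cc(CCCO[Si](C(C)C)(C(C)C)C(C)C)cc(/C=C(\OB(CCCC)CCCC)N2[C@H](Cc3ccccc3)COC2=O)c1OCc1ccccc1 | intermediate (not isolated)
19 | dibutylboron aldolate of 20 | COc1cc(CCCO[Si](C(C)C)(C(C)C)C(C)C)cc([C@@H](C(=O)N2[C@H](Cc3ccccc3)COC2=O)[C@@H](OB(CCCC)CCCC)c2ccc(O[Si](C(C)C)(C(C)C)C(C)C)c(OC)c2)c1OCc1ccccc1 | intermediate (not isolated)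
20 | (R)-4-benzyl-3-[(2R,3R)-2-{2-(benzyloxy)-3-methoxy-5-[3-(TIPSO)propyl]phenyl}-3-hydroxy-3-[3-methoxy-4-(TIPSO)phenyl]propanoyl]oxazolidin-2-one | COc1cc(CCCO[Si](C(C)C)(C(C)C)C(C)C)cc([C@@H](C(=O)N2[C@H](Cc3ccccc3)COC2=O)[C@@H](O)c2ccc(O[Si](C(C)C)(C(C)C)C(C)C)c(OC)c2)c1OCc1ccccc1 | intermediate
21 | (1R,2S)-2-{2-(benzyloxy)-3-methoxy-5-[3-(TIPSO)propyl]phenyl}-1-[3-methoxy-4-(TIPSO)phenyl]propane-1,3-diol | COc1cc(CCCO[Si](C(C)C)(C(C)C)C(C)C)cc([C@@H](CO)[C@@H](O)c2ccc(O[Si](C(C)C)(C(C)C)C(C)C)c(OC)c2)c1OCc1ccccc1 | intermediate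
22 | (1R,2S)-2-{2-hydroxy-3-methoxy-5-[3-(TIPSO)propyl]phenyl}-1-[3-methoxy-4-(TIPSO)phenyl]propane-1,3-diol (key-step precursor) | COc1cc(CCCO[Si](C(C)C)(C(C)C)C(C)C)cc([C@@H](CO)[C@@H](O)c2ccc(O[Si](C(C)C)(C(C)C)C(C)C)c(OC)c2)c1O | intermediate
23 | benzylic cation from 22 (para-silyloxy stabilised) | COc1cc(CCCO[Si](C(C)C)(C(C)C)C(C)C)cc([C@@H](CO)[CH+]c2ccc(O[Si](C(C)C)(C(C)C)C(C)C)c(OC)c2)c1O | intermediate (not isolated)
24 | {(2R,3S)-7-methoxy-2-[3-methoxy-4-(TIPSO)phenyl]-5-[3-(TIPSO)propyl]-2,3-dihydrobenzofuran-3-yl}methanol (key-step product) | COc1cc([C@@H]2Oc3c(OC)cc(CCCO[Si](C(C)C)(C(C)C)C(C)C)cc3[C@H]2CO)ccc1O[Si](C(C)C)(C(C)C)C(C)C | intermediate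
25 | p-coumaric acid | O=C(O)/C=C/c1ccc(O)cc1 | starting material
26 | triisopropylsilyl (E)-3-[4-(TIPSO)phenyl]prop-2-enoate | CC(C)[Si](OC(=O)/C=C/c1ccc(O[Si](C(C)C)(C(C)C)C(C)C)cc1)(C(C)C)C(C)C | intermediate (not isolated)
27 | (E)-3-[4-(TIPSO)phenyl]prop-2-enoic acid | O=C(O)/C=C/c1ccc(O[Si](C(C)C)(C(C)C)C(C)C)cc1 | intermediate
28 | {(2R,3S)-7-methoxy-2-[3-methoxy-4-(TIPSO)phenyl]-5-[3-(TIPSO)propyl]-2,3-dihydrobenzofuran-3-yl}methyl (E)-3-[4-(TIPSO)phenyl]prop-2-enoate | COc1cc([C@@H]2Oc3c(OC)cc(CCCO[Si](C(C)C)(C(C)C)C(C)C)cc3[C@H]2COC(=O)/C=C/c2ccc(O[Si](C(C)C)(C(C)C)C(C)C)cc2)ccc1O[Si](C(C)C)(C(C)C)C(C)C | intermediate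
29 | [(2R,3S)-2-(4-hydroxy-3-methoxyphenyl)-5-(3-hydroxypropyl)-7-methoxy-2,3-dihydrobenzofuran-3-yl]methyl (E)-3-(4-hydroxyphenyl)prop-2-enoate | COc1cc([C@@H]2Oc3c(OC)cc(CCCO)cc3[C@H]2COC(=O)/C=C/c2ccc(O)cc2)ccc1O | target

**Step count**

Total steps: 15. Longest linear sequence: 13 steps (1–7, 9–12, 14, 15); steps 8 and 13 are side branches.

**Steps most likely to fail**

1. Step 12. The ionised C2 may shed the C9 carbon as formaldehyde or lose H-3 to a stilbene, whose reprotonation would erode the C3 configuration. It may also alkylate a second electron-rich ring instead of closing, and trans control may be incomplete. The fallback keeps the O1–C2 closure but runs it through a neutral quinone methide under weak base instead of a free cation under acid.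
   - It sets out from 22. The aryl silyl ether para to the carbinol is removed selectively (TBAF, 1.1 equiv, THF, −20 °C), giving (1R,2S)-1-(4-hydroxy-3-methoxyphenyl)-2-{2-hydroxy-3-methoxy-5-[3-(TIPSO)propyl]phenyl}propane-1,3-diol F1.
   - Bromotrimethylsilane (CH2Cl2, 0 °C) converts the p-hydroxybenzylic carbinol into the benzylic bromide F2.
   - Brief shaking with saturated aqueous NaHCO3 eliminates HBr to the p-quinone methide F3.
   - The ortho phenol adds to F3 in a reversible 1,6-addition, which should settle on the trans-dihydrobenzofuran with a free guaiacyl phenol F4.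
   - Mitsunobu esterification of F4 with 27 (PPh3, DIAD, THF, 0 °C) uses the carboxylic acid, not the phenol, as pronucleophile and gives the mono-phenolic ester F5.
   - Desilylation of F5 under the conditions of step 15 comes back to the route at 29.

2. Step 9. Enolisation of the ortho-disubstituted arylacetyl imide may be slow, the deactivated aldehyde may add sluggishly or with poor facial selectivity, and the adduct may revert by retro-aldol. The fallback sets C3 by auxiliary-controlled alkylation instead and exploits the fact that either carbinol epimer is acceptable.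
   - It sets out from 15. The sodium enolate (NaHMDS, THF, −78 °C) is alkylated with benzyloxymethyl chloride on the face opposite the auxiliary benzyl group, giving the (S)-α-(benzyloxymethyl) imide F6.
   - LiBH4 reduction gives the (R)-2-aryl-3-(benzyloxy)propan-1-ol F7, and Dess–Martin oxidation gives the (S)-α-aryl aldehyde F8, which is used at once.
   - Commercial 4-bromo-2-methoxyphenol is silylated with 4 to the aryl bromide F9 and converted with magnesium into the arylmagnesium bromide F10.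
   - Addition of F10 to F8 at −78 °C gives the bis-benzyl carbinol F11 as a mixture of carbinol epimers.
   - Hydrogenolysis of both benzyl ethers (H2, Pd/C) comes back to the route at 22, accompanied by its (1S,2S) carbinol epimer F12; both enter step 12 and converge on 24.

3. Step 10. Under the basic hydride conditions the aldolate may fragment by retro-aldol, or the doubly activated α-hydrogen may epimerise, which would erode C3. The fallback blocks the aldol oxygen first.
   - It sets out from 20. Silylation (TESOTf, 2,6-lutidine, CH2Cl2, −78 °C) gives the O-triethylsilyl aldol imide F13, which cannot undergo retro-aldol.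
   - LiBH4 (MeOH, 1 equiv, THF, 0 °C) gives the mono-TES-protected diol F14.
   - Selective removal of the secondary TES ether (HF·pyridine, pyridine, THF, 0 °C) comes back to the route at 21.

**Further compounds**

F1 | step 12 | (1R,2S)-1-(4-hydroxy-3-methoxyphenyl)-2-{2-hydroxy-3-methoxy-5-[3-(TIPSO)propyl]phenyl}propane-1,3-diol | COc1cc(CCCO[Si](C(C)C)(C(C)C)C(C)C)cc([C@@H](CO)[C@@H](O)c2ccc(O)c(OC)c2)c1O
F2 | step 12 | (2S)-3-bromo-3-(4-hydroxy-3-methoxyphenyl)-2-{2-hydroxy-3-methoxy-5-[3-(TIPSO)propyl]phenyl}propan-1-ol (bromide epimers) | COc1cc(CCCO[Si](C(C)C)(C(C)C)C(C)C)cc([C@@H](CO)C(Br)c2ccc(O)c(OC)c2)c1O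
F3 | step 12 | p-quinone methide, 4-[(2S)-3-hydroxy-2-{2-hydroxy-3-methoxy-5-[3-(TIPSO)propyl]phenyl}propylidene]-2-methoxycyclohexa-2,5-dien-1-one | COC1=CC(=C[C@H](CO)c2cc(CCCO[Si](C(C)C)(C(C)C)C(C)C)cc(OC)c2O)C=CC1=O
F4 | step 12 | 4-{(2R,3S)-3-(hydroxymethyl)-7-methoxy-5-[3-(TIPSO)propyl]-2,3-dihydrobenzofuran-2-yl}-2-methoxyphenol | COc1cc([C@@H]2Oc3c(OC)cc(CCCO[Si](C(C)C)(C(C)C)C(C)C)cc3[C@H]2CO)ccc1O
F5 | step 12 | {(2R,3S)-2-(4-hydroxy-3-methoxyphenyl)-7-methoxy-5-[3-(TIPSO)propyl]-2,3-dihydrobenzofuran-3-yl}methyl (E)-3-[4-(TIPSO)phenyl]prop-2-enoate | COc1cc([C@@H]2Oc3c(OC)cc(CCCO[Si](C(C)C)(C(C)C)C(C)C)cc3[C@H]2COC(=O)/C=C/c2ccc(O[Si](C(C)C)(C(C)C)C(C)C)cc2)ccc1O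
F6 | step 9 | (R)-4-benzyl-3-[(S)-3-(benzyloxy)-2-{2-(benzyloxy)-3-methoxy-5-[3-(TIPSO)propyl]phenyl}propanoyl]oxazolidin-2-one | COc1cc(CCCO[Si](C(C)C)(C(C)C)C(C)C)cc([C@@H](COCc2ccccc2)C(=O)N2[C@H](Cc3ccccc3)COC2=O)c1OCc1ccccc1
F7 | step 9 | (R)-3-(benzyloxy)-2-{2-(benzyloxy)-3-methoxy-5-[3-(TIPSO)propyl]phenyl}propan-1-ol | COc1cc(CCCO[Si](C(C)C)(C(C)C)C(C)C)cc([C@@H](COCc2ccccc2)CO)c1OCc1ccccc1
F8 | step 9 | (S)-3-(benzyloxy)-2-{2-(benzyloxy)-3-methoxy-5-[3-(TIPSO)propyl]phenyl}propanal | COc1cc(CCCO[Si](C(C)C)(C(C)C)C(C)C)cc([C@@H](COCc2ccccc2)C=O)c1OCc1ccccc1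
F9 | step 9 | (4-bromo-2-methoxyphenoxy)triisopropylsilane | COc1cc(Br)ccc1O[Si](C(C)C)(C(C)C)C(C)C
F10 | step 9 | [3-methoxy-4-(TIPSO)phenyl]magnesium bromide | Br[Mg]c1ccc(O[Si](C(C)C)(C(C)C)C(C)C)c(OC)c1
F11 | step 9 | (2S)-3-(benzyloxy)-2-{2-(benzyloxy)-3-methoxy-5-[3-(TIPSO)propyl]phenyl}-1-[3-methoxy-4-(TIPSO)phenyl]propan-1-ol (carbinol epimers) | COc1cc(CCCO[Si](C(C)C)(C(C)C)C(C)C)cc([C@@H](COCc2ccccc2)C(O)c2ccc(O[Si](C(C)C)(C(C)C)C(C)C)c(OC)c2)c1OCc1ccccc1
F12 | step 9 | (1S,2S)-2-{2-hydroxy-3-methoxy-5-[3-(TIPSO)propyl]phenyl}-1-[3-methoxy-4-(TIPSO)phenyl]propane-1,3-diol (carbinol epimer of 22) | COc1cc(CCCO[Si](C(C)C)(C(C)C)C(C)C)cc([C@@H](CO)[C@H](O)c2ccc(O[Si](C(C)C)(C(C)C)C(C)C)c(OC)c2)c1O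
F13 | step 10 | (R)-4-benzyl-3-[(2R,3R)-2-{2-(benzyloxy)-3-methoxy-5-[3-(TIPSO)propyl]phenyl}-3-[3-methoxy-4-(TIPSO)phenyl]-3-(triethylsilyloxy)propanoyl]oxazolidin-2-one | COc1cc(CCCO[Si](C(C)C)(C(C)C)C(C)C)cc([C@@H](C(=O)N2[C@H](Cc3ccccc3)COC2=O)[C@@H](O[Si](CC)(CC)CC)c2ccc(O[Si](C(C)C)(C(C)C)C(C)C)c(OC)c2)c1OCc1ccccc1
F14 | step 10 | (2S,3R)-2-{2-(benzyloxy)-3-methoxy-5-[3-(TIPSO)propyl]phenyl}-3-[3-methoxy-4-(TIPSO)phenyl]-3-(triethylsilyloxy)propan-1-ol | COc1cc(CCCO[Si](C(C)C)(C(C)C)C(C)C)cc([C@@H](CO)[C@@H](O[Si](CC)(CC)CC)c2ccc(O[Si](C(C)C)(C(C)C)C(C)C)c(OC)c2)c1OCc1ccccc1
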